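## Analysis of the target

Cathafuran C (18) is a 2-arylbenzofuran in which C2 of a 6-hydroxybenzofuran is bonded to C5 of a 2,2-dimethyl-2H-chromene that carries a hydroxyl group at C7 and a prenyl group at C6. There is no stereocenter: the pyran C3=C4 bond is held cis by the ring and the side-chain alkene ends in two methyl groups, so the task is one of connectivity only. The benzene ring of the chromene (ring A) is pentasubstituted, with oxygen at C7 and C8a, three adjacent carbon substituents at C4a (pyran C4), C5 (benzofuran C2) and C6 (prenyl CH2), and one hydrogen at C8. The sensitive groups are the two free phenols and the electron-rich chromene double bond (oxidation), the prenyl alkene beside the C7 hydroxyl (acid closes it to a chroman), and both alkenes toward hydrogenation, which excludes benzyl ethers. The synthesis is hard because the biaryl bond at C5 lies between two ortho carbon substituents, and because carbon must be placed at C4a and C6 while C8, the site between the two oxygens that a resorcinol offers most readily to electrophiles and to lithiation, stays free. The plan rests on two facts: C5 is ortho to both C6 and C4a, and the pyran carbons C4, C3 and C2 with its two methyl groups are a second prenyl group closed oxidatively onto the C8a oxygen. Ring A is therefore a hidden symmetrical 4,6-diprenylresorcinol whose two aryl–CH2 bonds flank the carbon bearing the benzofuran, and a carboxyl group on that carbon can first steer a metal to both neighbors and then become C2 of the benzofuran.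

## Retrosynthetic reasoning

**O–Si bond on the benzofuran.** Target 18 is traced back to its silyl ether 17. The benzofuran phenol stays masked until the end so that the oxidative step before it meets only ring A phenols. The final fluoride unmasking touches neither the chromene nor the prenyl group.

**Pyran O1–C2 bond.** Cutting O1–C2 of 17 and returning hydrogen to C4 and C3 turns the pyran into a prenyl group beside a free phenol, which is the symmetrical resorcinol 15. In the forward sense a quinone oxidant takes a hydride from one benzylic CH2, the ortho-quinone methide 16 forms, and an oxa-6π electrocyclization closes the ring. The cut is made here because it uncovers the symmetry: the two possible closures of 15 give the same product, so the only open question is stopping after one.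

**Two acetal C–O bonds.** Diol 15 comes from the bis-MOM ether 14. MOM groups are chosen because they are small, stable to base and to the metal catalyst, able to coordinate, and removable under conditions the aryl silyl ether survives.

**Benzofuran C2=C3 and O1–C2 bonds.** Cutting these in 14 gives the benzoic acid 7, whose carboxyl carbon becomes C2, and the phosphonium salt 11, which supplies O1, C3 and the benzo ring. Forward, the acid chloride 12 acylates the phenol of 11 to give ester 13, whose ylide attacks the ester carbonyl in an intramolecular Wittig reaction. A biaryl cross-coupling at C5 was not chosen: it would have to join two rings at a carbon between two ortho substituents and would need a halide or metal there. The carboxyl group is a better handle because it also serves the next disconnection.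

**Two aryl–CH2 bonds (key disconnection).** Both prenyl groups of 7 are cut at once, giving the symmetrical acid 3 and two molecules of the tertiary allylic carbonate 5, by way of the monoprenylated acid 6. Both bonds are ortho to the carboxyl group and are identical, so one catalytic C–H functionalization can form them without any halogenation or prenyl-metal reagent. The forward reaction has to metalate only the two C–H bonds beside the carboxylate, leave the C–H bond between the ethers alone, deliver the linear prenyl isomer, and run twice.

**Precursors.** Acid 3 comes from ester 2 by saponification and 2 from the commercial diphenol 1 by acetal formation. Carbonate 5 comes from the commercial tertiary alcohol 4 by O-acylation. Salt 11 comes from the commercial aldehyde 8 through the mono-silyl ether 9 and the benzylic alcohol 10. All of this is routine chemistry, so the risk sits in the key step.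

## Alternatives that were turned down

**Alternative 1: pyran from an aryne and an enal.**
- **Disconnection:** the pyran is cut at O1–C8a, C4–C4a and O1–C2, so that ring A appears as an aryne and the pyran atoms come from 3-methylbut-2-enal (A3).
- **Forward key step:** fluoride-induced elimination of 3-fluoro-5-(methoxymethoxy)-2-(trimethylsilyl)phenyl trifluoromethanesulfonate (A2) gives the aryne. The carbonyl group of A3 adds across it with oxygen at the aryne carbon remote from fluorine, the four-membered adduct opens to an ortho-quinone methide, and oxa-6π closure gives 5-fluoro-7-(methoxymethoxy)-2,2-dimethyl-2H-chromene (A1).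
- **For:** one step builds the whole pyran in one defined orientation. Fluorine controls the aryne regiochemistry and later acidifies C6–H for metalation and prenylation. No statistical pyran closure arises, and on that point it is stronger than the chosen route.
- **Against:** the C5–F bond of A1 must finally become the C5–benzofuran bond. That is a cross-coupling of an unactivated aryl fluoride on an electron-rich ring, at the carbon flanked by C4a and C6. A2 needs several steps, aryne–aldehyde annulations compete with ene and multiple-insertion pathways, and the chromene alkene must survive organolithium chemistry.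
- **Comparison:** the chosen route makes the C5–heteroaryl bond by building the furan from the directing carboxyl group, not by coupling, and forms both ring A C–C bonds in one step. Step counts are similar, but Alternative 1 carries two uncertain steps (annulation and C–F arylation) against one.

**Alternative 2: benzofuran annulated onto an acetyl group.**
- **Disconnection:** benzofuran C3–C3a and O1–C7a, giving the methyl ketone 1-[7-(methoxymethoxy)-2,2-dimethyl-6-(3-methylbut-2-en-1-yl)-2H-chromen-5-yl]ethan-1-one (A5) and the dihaloarene 2-bromo-1-iodo-4-(methoxymethoxy)benzene (A6). In A6 the iodine stands para and the bromine meta to the protected oxygen.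
- **Forward key step:** a zerovalent palladium catalyst arylates the enolate of A5 at the C–I carbon of A6 and then closes the enolate oxygen onto the C–Br carbon. The product is 6-(methoxymethoxy)-2-[7-(methoxymethoxy)-2,2-dimethyl-6-(3-methylbut-2-en-1-yl)-2H-chromen-5-yl]benzofuran (A4). Bis-MOM ether A4 is one deprotection from 18.
- **For:** it is convergent and ends close to the target, since A4 already holds the whole skeleton. The new C–C bond forms at the methyl carbon, away from the crowded ring, so the ring closure is as strong as or stronger than the Wittig closure of step 8, which must attack a shielded carbonyl. The different reactivity of the iodide and the bromide of A6 fixes the orientation of the furan oxygen.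
- **Against:** all the difficulty moves into A5, a hexasubstituted benzene with an acetyl group between two carbon substituents. C5 is meta to both oxygens, so acylation cannot put the acetyl group there. A5 must come from a 3,5-dioxygenated aryl ketone or acid by the same ortho-functionalization that is the real problem. The enolate of a di-ortho-substituted aryl ketone arylates slowly and needs strong base with heat.
- **Comparison:** the chosen route supplies what Alternative 2 presupposes, namely the substituted ring A in one catalytic step, and uses one carbon twice, as director and as benzofuran C2. Making A5 alone would take about as many steps as the whole sequence to 14, and A6 would have to be prepared as well.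

**Alternative 3: Diels–Alder construction of ring A.**
- **Disconnection:** ring A itself at C5–C6 and C4a–C8a, giving 1-methoxy-7-methyl-1,3-bis(trimethylsilyloxy)octa-1,3,6-triene (A8) and methyl 3-[6-(methoxymethoxy)benzofuran-2-yl]prop-2-ynoate (A9).
- **Forward key step:** [4+2] cycloaddition, aromatization by loss of the alkoxy group, and desilylation give methyl 2,4-dihydroxy-6-[6-(methoxymethoxy)benzofuran-2-yl]-5-(3-methylbut-2-en-1-yl)benzoate (A7).
- **For:** polarity matching (nucleophilic diene terminus to the β-carbon of the ynoate) places the prenyl group, the benzofuran and a carbon handle on three adjacent carbons with no arene substitution at all. The two hydroxyls of A7 differ, since one is chelated to the ester, so a later pyran closure would not be statistical. On regiochemical certainty it is stronger than the chosen route.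
- **Against:** A8 is substituted at its reacting terminus and A9 carries a heteroaryl group at its β-carbon, and both slow the cycloaddition. Forcing conditions endanger the silyl enol ethers. The ester of A7 supplies only C4, so several more steps at a carbon beside the benzofuran are needed to add C3 and C2. A9 itself needs a preformed benzofuran alkyne.
- **Comparison:** the chosen route starts from commodity aromatics, forms two C–C bonds in one catalytic step, and brings the pyran carbons in as a prenyl group that needs only one oxidation. It is shorter, at the price of the late mono-cyclization issue.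

Key step: step 4

Remark on the chemistry: 18 has no stereocenter, so no step has to set configuration. Methyl 3,5-dihydroxybenzoate (1) is taken as the ring A starting material in place of the free acid, which avoids cleaving a MOM ester, and the benzofuran oxygen is carried as a triisopropylsilyl ether.

## Route

Step 1
Reactants: 1 methyl 3,5-dihydroxybenzoate
Product: 2 methyl 3,5-bis(methoxymethoxy)benzoate
Conditions: MOMCl (2.5 equiv), i-Pr2NEt, CH2Cl2, 0 °C to rt
Reagents that add atoms: chloromethyl methyl ether, COCCl
Why: Both phenols are alkylated by the α-chloro ether through its oxocarbenium ion under amine base (acetal-forming O-alkylation); the ester keeps the carboxyl group out of the reaction.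

Step 2
Reactants: 2 methyl 3,5-bis(methoxymethoxy)benzoate
Product: 3 3,5-bis(methoxymethoxy)benzoic acid
Conditions: LiOH·H2O, THF/MeOH/H2O, 50 °C; then 1 M HCl to pH 3, 0 °C
Reagents that add atoms: lithium hydroxide, [Li+].[OH-]
Why: Saponification of an unhindered methyl benzoate; the MOM acetals are stable to base, and the cold, brief acidification frees the acid without touching them.

Step 3
Reactants: 4 2-methylbut-3-en-2-ol
Product: 5 tert-butyl 2-methylbut-3-en-2-yl carbonate
Conditions: n-BuLi, THF, 0 °C; then Boc2O, 0 °C to rt
Reagents that add atoms: di-tert-butyl dicarbonate, CC(C)(C)OC(=O)OC(=O)OC(C)(C)C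
Why: The lithium alkoxide of the tertiary alcohol attacks a carbonyl group of Boc2O and expels tert-butyl carbonate (O-acylation of an alkoxide); prior deprotonation is needed because the tertiary alcohol is a poor nucleophile.

Step 4
Reactants: 3 3,5-bis(methoxymethoxy)benzoic acid; 5 tert-butyl 2-methylbut-3-en-2-yl carbonate (3 equiv)
Product: 7 3,5-bis(methoxymethoxy)-2,6-bis(3-methylbut-2-en-1-yl)benzoic acid, via monoprenylated acid 6 (not isolated)
Conditions: [RuCl2(p-cymene)]2 (5 mol %), K3PO4 (0.5 equiv), MeCN, 60 °C; aq. citric acid work-up
Reagents that add atoms: none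
Why: Proposed new method: the carboxylate of 3 binds the divalent ruthenium center and delivers it to an ortho C–H bond by carboxylate-assisted concerted metalation–deprotonation, giving a five-membered ruthenacycle; the monosubstituted alkene of 5 then inserts into the aryl–Ru bond with the aryl group going to the unsubstituted CH2 terminus, and β-oxygen elimination of the tert-butyl carbonate group (lost as CO2 and tert-butoxide, which takes up the proton) leaves the aryl–CH2–CH=C(CH3)2 unit and returns divalent ruthenium without an external oxidant. The same cycle then runs on 6 at its remaining ortho carbon and gives 7. The closest known reaction type is the carboxylate-directed ortho C–H allylation of benzoic acids with allylic acetates, carbonates or alcohols under [RuCl2(p-cymene)]2 or [Cp*RhCl2]2 (trivalent rhodium) catalysis, known for single allylation with simple allyl partners; new here is a double, linear-selective prenylation with a tertiary allylic carbonate at two positions that are each flanked by an ether. No ring is closed and no stereocenter is formed, and the new alkene carries two identical methyl groups, so no geometry has to be controlled. The site selectivity needed is C2 and C6 against C4: only C2 and C6 can form a chelate with the carboxylate, whereas C4, the usual site of lithiation and electrophilic attack between the two ethers, is out of its reach. Linear against branched selectivity follows from insertion at the unhindered alkene terminus and elimination of the only β-leaving group, which moves the double bond into the trisubstituted position. Complete double substitution is driven by the excess of 5 and by the free ortho C–H bond that the carboxylate of 6 still has; the small, coordinating MOM ethers keep the flanked positions accessible.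

Step 5
Reactants: 8 2,4-dihydroxybenzaldehyde
Product: 9 2-hydroxy-4-(triisopropylsilyloxy)benzaldehyde
Conditions: TIPSCl (1.05 equiv), imidazole, CH2Cl2, 0 °C
Reagents that add atoms: chlorotriisopropylsilane, CC(C)[Si](Cl)(C(C)C)C(C)C
Why: The 2-hydroxyl is hydrogen-bonded to the aldehyde and more hindered, so silylation under imidazole takes the 4-hydroxyl selectively (selective O-silylation).

Step 6
Reactants: 9 2-hydroxy-4-(triisopropylsilyloxy)benzaldehyde
Product: 10 2-(hydroxymethyl)-5-(triisopropylsilyloxy)phenol
Conditions: NaBH4, MeOH/THF, 0 °C; aq. NH4Cl work-up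
Reagents that add atoms: none
Why: Borohydride reduction of the aldehyde to the benzylic alcohol; the aryl silyl ether is unaffected, and the near-neutral work-up avoids ionization of the electron-rich salicyl alcohol.

Step 7
Reactants: 10 2-(hydroxymethyl)-5-(triisopropylsilyloxy)phenol
Product: 11 [2-hydroxy-4-(triisopropylsilyloxy)benzyl]triphenylphosphonium bromide
Conditions: PPh3·HBr, MeCN, rt to 50 °C
Reagents that add atoms: triphenylphosphine hydrobromide, [Br-].[PH+](c1ccccc1)(c1ccccc1)c1ccccc1
Why: The acid salt ionizes the benzylic alcohol, whose cation is stabilized by the ortho-hydroxyl and para-silyloxy groups, and the phosphine traps it (SN1-type formation of a benzylphosphonium salt); the bulky aryl TIPS ether should withstand this weak acid in an aprotic solvent, which an aryl MOM ether might not.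

Step 8
Reactants: 7 3,5-bis(methoxymethoxy)-2,6-bis(3-methylbut-2-en-1-yl)benzoic acid; 11 [2-hydroxy-4-(triisopropylsilyloxy)benzyl]triphenylphosphonium bromide
Product: 14 2-[3,5-bis(methoxymethoxy)-2,6-bis(3-methylbut-2-en-1-yl)phenyl]-6-(triisopropylsilyloxy)benzofuran, via acid chloride 12 (not isolated), via acyloxybenzylphosphonium bromide 13 (not isolated)
Conditions: 1-chloro-N,N,2-trimethylprop-1-en-1-amine (Ghosez's reagent, 1.05 equiv), CH2Cl2, 0 °C to rt; then 11, Et3N (4 equiv), PhMe, rt then 110 °C
Reagents that add atoms: none
Why: The α-chloroenamine forms the acid chloride under neutral conditions that spare the MOM ethers and prenyl groups, and the aroyl chloride acylates the phenoxide of 11. Et3N then forms the ylide of 13, which attacks the aryl ester carbonyl in a five-membered transition state, and loss of triphenylphosphine oxide gives the C2=C3 bond (intramolecular Wittig reaction of an ester); ortho-substituted aroyl esters are expected to close in this reaction, though more slowly.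

Step 9
Reactants: 14 2-[3,5-bis(methoxymethoxy)-2,6-bis(3-methylbut-2-en-1-yl)phenyl]-6-(triisopropylsilyloxy)benzofuran
Product: 15 4,6-bis(3-methylbut-2-en-1-yl)-5-[6-(triisopropylsilyloxy)benzofuran-2-yl]benzene-1,3-diol
Conditions: HCl (1.25 M in MeOH), MeOH/THF, rt
Reagents that add atoms: none
Why: Acid-catalyzed acetal exchange with methanol cleaves both aryl MOM ethers; dilute acid at room temperature should leave the hindered aryl TIPS ether in place and is too mild for addition of the freed phenols to the prenyl alkenes.

Step 10
Reactants: 15 4,6-bis(3-methylbut-2-en-1-yl)-5-[6-(triisopropylsilyloxy)benzofuran-2-yl]benzene-1,3-diol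
Product: 17 2,2-dimethyl-6-(3-methylbut-2-en-1-yl)-5-[6-(triisopropylsilyloxy)benzofuran-2-yl]-2H-chromen-7-ol, via ortho-quinone methide 16 (not isolated)
Conditions: DDQ (1.0 equiv, added in portions), PhMe, 80 °C
Reagents that add atoms: none
Why: DDQ takes a benzylic hydride from one prenyl CH2 that is activated by an ortho and a para hydroxyl, loss of the phenol proton gives 16, and oxa-6π electrocyclization closes the pyran (oxidative cyclization of an ortho-prenylphenol). The two prenyl groups of 15 are equivalent, so either closure gives 17; one equivalent of oxidant is used and the reaction is stopped before full conversion, so that the second closure is held back and unreacted 15 can be recycled.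

Step 11
Reactants: 17 2,2-dimethyl-6-(3-methylbut-2-en-1-yl)-5-[6-(triisopropylsilyloxy)benzofuran-2-yl]-2H-chromen-7-ol
Product: 18 cathafuran C, 5-(6-hydroxybenzofuran-2-yl)-2,2-dimethyl-6-(3-methylbut-2-en-1-yl)-2H-chromen-7-ol
Conditions: TBAF, AcOH, THF, 0 °C
Reagents that add atoms: none
Why: Fluoride cleaves the aryl O–Si bond (desilylation); buffering with AcOH keeps the medium near neutral, so the phenols, the chromene and the prenyl group are left alone.

## Compound list

1 | methyl 3,5-dihydroxybenzoate | COC(=O)c1cc(O)cc(O)c1 | starting material
2 | methyl 3,5-bis(methoxymethoxy)benzoate | COCOc1cc(OCOC)cc(c1)C(=O)OC | intermediate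
3 | 3,5-bis(methoxymethoxy)benzoic acid | COCOc1cc(OCOC)cc(c1)C(=O)O | intermediate
4 | 2-methylbut-3-en-2-ol | CC(C)(O)C=C | starting material
5 | tert-butyl 2-methylbut-3-en-2-yl carbonate | CC(C)(C)OC(=O)OC(C)(C)C=C | intermediate
6 | 3,5-bis(methoxymethoxy)-2-(3-methylbut-2-en-1-yl)benzoic acid | COCOc1cc(OCOC)c(CC=C(C)C)c(C(=O)O)c1 | intermediate
7 | 3,5-bis(methoxymethoxy)-2,6-bis(3-methylbut-2-en-1-yl)benzoic acid | COCOc1cc(OCOC)c(CC=C(C)C)c(C(=O)O)c1CC=C(C)C | intermediate
8 | 2,4-dihydroxybenzaldehyde | O=Cc1ccc(O)cc1O | starting material
9 | 2-hydroxy-4-(triisopropylsilyloxy)benzaldehyde | O=Cc1ccc(O[Si](C(C)C)(C(C)C)C(C)C)cc1O | intermediate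
10 | 2-(hydroxymethyl)-5-(triisopropylsilyloxy)phenol | OCc1ccc(O[Si](C(C)C)(C(C)C)C(C)C)cc1O | intermediate
11 | [2-hydroxy-4-(triisopropylsilyloxy)benzyl]triphenylphosphonium bromide | [Br-].Oc1cc(O[Si](C(C)C)(C(C)C)C(C)C)ccc1C[P+](c1ccccc1)(c1ccccc1)c1ccccc1 | intermediate
12 | 3,5-bis(methoxymethoxy)-2,6-bis(3-methylbut-2-en-1-yl)benzoyl chloride | COCOc1cc(OCOC)c(CC=C(C)C)c(C(Cl)=O)c1CC=C(C)C | intermediate
13 | {2-[3,5-bis(methoxymethoxy)-2,6-bis(3-methylbut-2-en-1-yl)benzoyloxy]-4-(triisopropylsilyloxy)benzyl}triphenylphosphonium bromide | [Br-].COCOc1cc(OCOC)c(CC=C(C)C)c(C(=O)Oc2cc(O[Si](C(C)C)(C(C)C)C(C)C)ccc2C[P+](c2ccccc2)(c2ccccc2)c2ccccc2)c1CC=C(C)C | intermediate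
14 | 2-[3,5-bis(methoxymethoxy)-2,6-bis(3-methylbut-2-en-1-yl)phenyl]-6-(triisopropylsilyloxy)benzofuran | COCOc1cc(OCOC)c(CC=C(C)C)c(-c2cc3ccc(O[Si](C(C)C)(C(C)C)C(C)C)cc3o2)c1CC=C(C)C | intermediate
15 | 4,6-bis(3-methylbut-2-en-1-yl)-5-[6-(triisopropylsilyloxy)benzofuran-2-yl]benzene-1,3-diol | Oc1cc(O)c(CC=C(C)C)c(-c2cc3ccc(O[Si](C(C)C)(C(C)C)C(C)C)cc3o2)c1CC=C(C)C | intermediate
16 | 3-hydroxy-6-(3-methylbut-2-en-1-ylidene)-4-(3-methylbut-2-en-1-yl)-5-[6-(triisopropylsilyloxy)benzofuran-2-yl]cyclohexa-2,4-dien-1-one | O=C1C=C(O)C(CC=C(C)C)=C(c2cc3ccc(O[Si](C(C)C)(C(C)C)C(C)C)cc3o2)C1=CC=C(C)C | intermediate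
17 | 2,2-dimethyl-6-(3-methylbut-2-en-1-yl)-5-[6-(triisopropylsilyloxy)benzofuran-2-yl]-2H-chromen-7-ol | CC(C)=CCc1c(O)cc2c(c1-c1cc3ccc(O[Si](C(C)C)(C(C)C)C(C)C)cc3o1)C=CC(C)(C)O2 | intermediate
18 | cathafuran C, 5-(6-hydroxybenzofuran-2-yl)-2,2-dimethyl-6-(3-methylbut-2-en-1-yl)-2H-chromen-7-ol | CC(C)=CCc1c(O)cc2c(c1-c1cc3ccc(O)cc3o1)C=CC(C)(C)O2 | target

## Step count and uncertain steps

Total: 11 steps. Longest linear sequence: 7 steps (steps 1, 2, 4, 8, 9, 10, 11 from 1; the branch from 8 through steps 5, 6, 7 and then 8 to 11 is equally long).

**Step 4 (key step, proposed new method).**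
- What may go wrong: the second metalation may stall once the first prenyl group twists the carboxylate of 6 out of the ring plane. The flanking acetal may slow metalation. The carboxylate may be O-prenylated instead of directing. A ruthenium hydride may move the new double bond into conjugation with the ring.
- Fallback by known chemistry, from 2 back to 7: ester 2 is brominated twice with NBS in MeCN at the two positions that are para to one ether and ortho to the other, giving methyl 2,6-dibromo-3,5-bis(methoxymethoxy)benzoate F1. A twofold Stille coupling with tributyl(3-methylbut-2-en-1-yl)stannane under a zerovalent palladium catalyst (Pd2(dba)3, P(t-Bu)3, CsF, dioxane, 100 °C) gives methyl 3,5-bis(methoxymethoxy)-2,6-bis(3-methylbut-2-en-1-yl)benzoate F2. The hindered methyl ester is then cleaved at the methyl carbon by SN2 attack of n-PrSLi in DMPU at rt, and acidification gives 7.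

**Step 8.**
- What may go wrong: the ylide carbon has to attack an ester carbonyl shielded by two ortho CH2 groups. Ring closure may be too slow, so that ylide hydrolysis or ester cleavage takes over. The acid chloride may also be lost by ionization and attack of an ortho prenyl alkene on the acylium carbon.
- Fallback, from 7 back to 14, which forms the furan away from the crowded carbon: LiAlH4 in THF reduces 7 to [3,5-bis(methoxymethoxy)-2,6-bis(3-methylbut-2-en-1-yl)phenyl]methanol F3. Dess–Martin oxidation buffered with NaHCO3 gives 3,5-bis(methoxymethoxy)-2,6-bis(3-methylbut-2-en-1-yl)benzaldehyde F4. Ohira–Bestmann homologation (dimethyl (1-diazo-2-oxopropyl)phosphonate, K2CO3, MeOH) gives 3-ethynyl-1,5-bis(methoxymethoxy)-2,4-bis(3-methylbut-2-en-1-yl)benzene F5. Purchased 4-iodobenzene-1,3-diol F6 is silylated with TIPSCl and imidazole at the hydroxyl remote from iodine to give 2-iodo-5-(triisopropylsilyloxy)phenol F7. Sonogashira coupling of F5 with F7 (PdCl2(PPh3)2, CuI, Et3N, DMF, 60 °C) gives 2-{[3,5-bis(methoxymethoxy)-2,6-bis(3-methylbut-2-en-1-yl)phenyl]ethynyl}-5-(triisopropylsilyloxy)phenol F8, which closes in the same flask by 5-endo-dig attack of the phenol on the alkyne to give 14.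

**Step 10.**
- What may go wrong: over-oxidation. The second prenyl/hydroxyl pair of 17 closes at a rate comparable to the first, so the step is limited to roughly statistical selectivity and depends on partial conversion and recycling of 15. The quinone methide may also tautomerize to a diene and not cyclize.
- Fallback, from 1 back to 18, which moves the statistical event to the first step on the cheapest material and makes the ring closure site-specific:
  - One equivalent of MOMCl with i-Pr2NEt converts 1 into methyl 3-hydroxy-5-(methoxymethoxy)benzoate F9, with 1 and 2 recovered.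
  - SEMCl and i-Pr2NEt give methyl 3-(methoxymethoxy)-5-{[2-(trimethylsilyl)ethoxy]methoxy}benzoate F10, and LiOH gives 3-(methoxymethoxy)-5-{[2-(trimethylsilyl)ethoxy]methoxy}benzoic acid F11.
  - The conditions of step 4 with 5 give 3-(methoxymethoxy)-2,6-bis(3-methylbut-2-en-1-yl)-5-{[2-(trimethylsilyl)ethoxy]methoxy}benzoic acid F12.
  - The conditions of step 8 with 11 give 2-[3-(methoxymethoxy)-2,6-bis(3-methylbut-2-en-1-yl)-5-{[2-(trimethylsilyl)ethoxy]methoxy}phenyl]-6-(triisopropylsilyloxy)benzofuran F13.
  - TBAF in THF/DMPU at 60 °C removes the SEM and TIPS groups but not the MOM ether, giving 2-[3-hydroxy-5-(methoxymethoxy)-2,6-bis(3-methylbut-2-en-1-yl)phenyl]benzofuran-6-ol F14, which has a single free ring A hydroxyl.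
  - A Wacker-type oxidative cyclization with a divalent palladium catalyst (Pd(OAc)2, KHCO3, DMSO/H2O, O2, 60 °C) gives 2-[7-(methoxymethoxy)-2,2-dimethyl-6-(3-methylbut-2-en-1-yl)-2H-chromen-5-yl]benzofuran-6-ol F15. Only the alkene beside the free hydroxyl can undergo intramolecular oxypalladation followed by β-hydride elimination.
  - Methanolic HCl as in step 9 removes the last MOM group and gives 18.

## Further compounds

F1 | step 4 | methyl 2,6-dibromo-3,5-bis(methoxymethoxy)benzoate | COC(=O)c1c(Br)c(OCOC)cc(OCOC)c1Br
F2 | step 4 | methyl 3,5-bis(methoxymethoxy)-2,6-bis(3-methylbut-2-en-1-yl)benzoate | COC(=O)c1c(CC=C(C)C)c(OCOC)cc(OCOC)c1CC=C(C)C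
F3 | step 8 | [3,5-bis(methoxymethoxy)-2,6-bis(3-methylbut-2-en-1-yl)phenyl]methanol | COCOc1cc(OCOC)c(CC=C(C)C)c(CO)c1CC=C(C)C
F4 | step 8 | 3,5-bis(methoxymethoxy)-2,6-bis(3-methylbut-2-en-1-yl)benzaldehyde | COCOc1cc(OCOC)c(CC=C(C)C)c(C=O)c1CC=C(C)C
F5 | step 8 | 3-ethynyl-1,5-bis(methoxymethoxy)-2,4-bis(3-methylbut-2-en-1-yl)benzene | COCOc1cc(OCOC)c(CC=C(C)C)c(C#C)c1CC=C(C)C
F6 | step 8 | 4-iodobenzene-1,3-diol (purchased) | Oc1ccc(I)c(O)c1
F7 | step 8 | 2-iodo-5-(triisopropylsilyloxy)phenol | Oc1cc(O[Si](C(C)C)(C(C)C)C(C)C)ccc1I
F8 | step 8 | 2-{[3,5-bis(methoxymethoxy)-2,6-bis(3-methylbut-2-en-1-yl)phenyl]ethynyl}-5-(triisopropylsilyloxy)phenol | COCOc1cc(OCOC)c(CC=C(C)C)c(C#Cc2ccc(O[Si](C(C)C)(C(C)C)C(C)C)cc2O)c1CC=C(C)C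
F9 | step 10 | methyl 3-hydroxy-5-(methoxymethoxy)benzoate | COC(=O)c1cc(O)cc(OCOC)c1
F10 | step 10 | methyl 3-(methoxymethoxy)-5-{[2-(trimethylsilyl)ethoxy]methoxy}benzoate | COC(=O)c1cc(OCOC)cc(OCOCC[Si](C)(C)C)c1
F11 | step 10 | 3-(methoxymethoxy)-5-{[2-(trimethylsilyl)ethoxy]methoxy}benzoic acid | OC(=O)c1cc(OCOC)cc(OCOCC[Si](C)(C)C)c1
F12 | step 10 | 3-(methoxymethoxy)-2,6-bis(3-methylbut-2-en-1-yl)-5-{[2-(trimethylsilyl)ethoxy]methoxy}benzoic acid | COCOc1cc(OCOCC[Si](C)(C)C)c(CC=C(C)C)c(C(=O)O)c1CC=C(C)C
F13 | step 10 | 2-[3-(methoxymethoxy)-2,6-bis(3-methylbut-2-en-1-yl)-5-{[2-(trimethylsilyl)ethoxy]methoxy}phenyl]-6-(triisopropylsilyloxy)benzofuran | COCOc1cc(OCOCC[Si](C)(C)C)c(CC=C(C)C)c(-c2cc3ccc(O[Si](C(C)C)(C(C)C)C(C)C)cc3o2)c1CC=C(C)C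
F14 | step 10 | 2-[3-hydroxy-5-(methoxymethoxy)-2,6-bis(3-methylbut-2-en-1-yl)phenyl]benzofuran-6-ol | COCOc1cc(O)c(CC=C(C)C)c(-c2cc3ccc(O)cc3o2)c1CC=C(C)C
F15 | step 10 | 2-[7-(methoxymethoxy)-2,2-dimethyl-6-(3-methylbut-2-en-1-yl)-2H-chromen-5-yl]benzofuran-6-ol | CC(C)=CCc1c(OCOC)cc2c(c1-c1cc3ccc(O)cc3o1)C=CC(C)(C)O2
A1 | alternative 1 | 5-fluoro-7-(methoxymethoxy)-2,2-dimethyl-2H-chromene | COCOc1cc(F)c2C=CC(C)(C)Oc2c1
A2 | alternative 1 | 3-fluoro-5-(methoxymethoxy)-2-(trimethylsilyl)phenyl trifluoromethanesulfonate | COCOc1cc(F)c([Si](C)(C)C)c(OS(=O)(=O)C(F)(F)F)c1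
A3 | alternative 1 | 3-methylbut-2-enal | CC(C)=CC=O
A4 | alternative 2 | 6-(methoxymethoxy)-2-[7-(methoxymethoxy)-2,2-dimethyl-6-(3-methylbut-2-en-1-yl)-2H-chromen-5-yl]benzofuran | CC(C)=CCc1c(OCOC)cc2c(c1-c1cc3ccc(OCOC)cc3o1)C=CC(C)(C)O2
A5 | alternative 2 | 1-[7-(methoxymethoxy)-2,2-dimethyl-6-(3-methylbut-2-en-1-yl)-2H-chromen-5-yl]ethan-1-one | CC(C)=CCc1c(OCOC)cc2c(c1C(C)=O)C=CC(C)(C)O2
A6 | alternative 2 | 2-bromo-1-iodo-4-(methoxymethoxy)benzene | COCOc1ccc(I)c(Br)c1
A7 | alternative 3 | methyl 2,4-dihydroxy-6-[6-(methoxymethoxy)benzofuran-2-yl]-5-(3-methylbut-2-en-1-yl)benzoate | COC(=O)c1c(O)cc(O)c(CC=C(C)C)c1-c1cc2ccc(OCOC)cc2o1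
A8 | alternative 3 | 1-methoxy-7-methyl-1,3-bis(trimethylsilyloxy)octa-1,3,6-triene | COC(O[Si](C)(C)C)=CC(O[Si](C)(C)C)=CCC=C(C)C
A9 | alternative 3 | methyl 3-[6-(methoxymethoxy)benzofuran-2-yl]prop-2-ynoate | COC(=O)C#Cc1cc2ccc(OCOC)cc2o1
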